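Readings and results stem from a simulated flask for substances that don't exist; noise was put on by code.

**Partner ledger.** However the catalyst swaps the hands, each unit of product costs one unit of coupling partner, so the partner charge divides into coupled, decomposed and left.

| flask | left-handed substrate | right-handed substrate | coupling partner | racemization catalyst | remark | time |
|---|---|---|---|---|---|---|
| Tuesday's | 0.50 M | 0.50 M | 2 M | 11 mM | the very flask that is asked about, followed so far |  |
| flask | 0.50 M | 0.50 M | 2.00 M | 11 mM |  | 30 min |

Tuesday's run (percent of the left-handed substrate and right-handed substrate together charged)

| time / min | left-handed product / % | right-handed product / % |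
|---|---|---|
| 0.833 | 5.1 | 3.2 |
| 1.50 | 8.8 | 4.9 |
| 2.50 | 13.1 | 7.4 |
| 3.00 | 15.1 | 8.9 |
| 4.00 | 19.0 | 10.6 |
| 5.00 | 20.7 | 12.4 |
| 6.00 | 24.3 | 14.5 |

(scatter of a reading: 0.3 percentage points)

* left-handed product and right-handed product together, in percent of the left-handed substrate and right-handed substrate charged together, at 30 min
* excess of left-handed product over right-handed product in the product at 30 min
* whether the exchange between left-handed substrate and right-handed substrate keeps pace with the reaction: how far the product's excess at 30 min gets from its value without exchange to its value with instant exchange (above 80 % keeps pace, below 20 % hardly takes part, else lags behind)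

- coupling partner is single-handed; left-handed substrate and right-handed substrate are mirror images of each other, charged as a racemate, each of them at the stated concentration
- the numbers in the tables scatter with a standard deviation of 0.3 percentage points
- candidate steps: coupling partner + right-handed substrate -> right-handed product; 2 racemization catalyst -> spent catalyst; 2 racemization catalyst <-> resting dimer; left-handed substrate + racemization catalyst <-> right-handed substrate + racemization catalyst; coupling partner -> decomposed reagent; coupling partner + left-handed substrate -> left-handed product
- an excess is below zero if the other one leads
- the handed part of coupling partner does not stay in what it makes, so the products of the two hands are mirror images too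

**Exposure.** Call exposure g the mean over the two hands of the logarithm of the reciprocal fraction left, with those fractions reckoned from the products. A swap raises one fraction and lowers the other, so it nearly cancels in g. Tuesday's run gives g = 0.278 at 3.00 min and 0.504 at 6.00 min. The second window gains 0.814 of the first. Exposure grows in step with partner, so I read partner at 6.00 min as 0.663 of its charge.

**The crossing.** Coupling took 38.8 % of the substrate charge, and decomposition took the rest of the missing partner. Per unit of exposure this gives the crossing fraction 0.566: the fraction of substrate left at which coupling and decomposition use partner equally, at any partner level. It is a reading and carries the scatter. Tuesday's run ended above it, at 61 percentage points.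

**The reckoning.** The ledger runs out of partner at g = 2.01, which leaves a span of 1.50. The early rate gives a mean constant of 0.0513 M⁻¹ min⁻¹. Closing the span exponentially from 1.33 M of partner gives g = 1.50 at 30 min, so equal hands would yield 77.7 %.

**Weak link.** Equal hands is the weak assumption. The selectivity factor read at 6.00 min is 1.94, and hands without exchange yield 75.0 %. Exchange lies between these, so I commit to 76.4 %.

The forecast says 83 % (74 % to 91 %), a yield above mine, with an excess of 18 % (10 % to 28 %) and exchange that lags behind, these last two on the words “A modest exchange is my best guess”.

**The flask.** It gives 75.9 % against my 76.4 %, an excess of 18.7 %, and exchange that lags behind, 25 % of the way.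

    coupling partner + right-handed substrate → right-handed product (k = 0.0340 M⁻¹ min⁻¹)
    2 racemization catalyst → spent catalyst (k = 2.50 M⁻¹ min⁻¹)
    2 racemization catalyst ⇌ resting dimer (K = 21.0 M⁻¹, k = 6.30 M⁻¹ min⁻¹)
    left-handed substrate + racemization catalyst ⇌ right-handed substrate + racemization catalyst, rate k4*[racemization catalyst]*[left-handed substrate] forward; the back reaction follows from the equilibrium constant (k = 3.10 M⁻¹ min⁻¹)
    coupling partner → decomposed reagent (k = 0.0240 min⁻¹)
    coupling partner + left-handed substrate → left-handed product (k = 0.0650 M⁻¹ min⁻¹)

**Past the crossing.** At 30.0 min the flask holds 24.1 % of its substrate charge, below the crossing fraction 0.566, and decomposition uses partner 4.1 times as fast as the coupling of left-handed substrate alone. The neighbour charged with 0.50 M of partner still holds 72.9 % at 30.0 min, above the crossing, and there coupling has taken 0.271 M of partner against 0.155 M decomposed.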